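**Plan**

1. Retrosynthesis: the two O–SO3H bonds (on the C7 oxygen and on the C4 oxygen) are cut first. The C7–O bond is then taken back through the aldehyde and its dimethyl acetal to a methyl group, and C2–Br and C3–Br are cut last, which leads to 2-methoxy-4-methylphenol.
2. Numbering: C1 carries the benzylic carbon C7, C2 and C3 carry Br, C4 the sulfated oxygen, C5 the free OH, and C6 is CH. The enabling feature is that C7 lies para to the C4 oxygen, so a free C4 phenol flanked by C3–Br and C5–OMe relays a two-electron oxidation to C7 through a para-quinone methide.
3. Forward: dibromination of the cresol, anodic oxidation of the methyl group to the acetal (two C7–O bonds), hydrolysis, O-demethylation, C4 sulfation, C5 acetylation, reduction, then C7 sulfation with deacetylation.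
4. The benzene ring is bought and no ring is formed. The target has no stereocentre and no stereogenic double bond, so no stereocontrol is needed.

Key step: step 2

Assumption: the target SMILES is the free-acid drawing of a bis(sulfate) that is only stable as a salt. Every sulfate monoester (14, 16, 17, 18, 19 and F5) is therefore written as the hydrogen sulfate but would be handled as its potassium salt, and 19 would be isolated as the dipotassium salt.

**Route**

Step 1
Reactants: 1 2-methoxy-4-methylphenol; 2 bromine
Product: 4 2,3-dibromo-6-methoxy-4-methylphenol, via monobromide 3 (not isolated)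
Conditions: Br2 (2.1 equiv), AcOH, 15 °C to rt, dark
Reagents that add atoms: bromine, BrBr
Why: Electrophilic aromatic bromination in which the hydroxyl directs one bromine ortho to itself (C3) and the methoxy group directs the other para to itself (C2), while the remaining position C6 lies between the methyl and methoxy groups and is the least activated and most hindered, and ionic conditions in the dark leave the methyl group untouched.

Step 2
Reactants: 4 2,3-dibromo-6-methoxy-4-methylphenol; 5 methanol
Product: 9 2,3-dibromo-4-(dimethoxymethyl)-6-methoxyphenol, via quinone methide 6 (not isolated), via benzylic methyl ether 7 (not isolated), via methoxy quinone methide 8 (not isolated)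
Conditions: graphite anode, Pt cathode, undivided cell, NaOMe (0.5 equiv), MeOH, constant current, ca. 4.5 F/mol, 15–20 °C
Reagents that add atoms: methanol, CO
Why: In basic methanol 4 is present as its phenoxide, which gives up two electrons at graphite and a proton from C7 (from the phenoxonium ion or by disproportionation of the phenoxyl radical) to form quinone methide 6; methoxide adds to the exocyclic C7 and rearomatises the ring to 7, and a second identical cycle through 8 should deliver acetal 9, while methanol is reduced to hydrogen and methoxide at the cathode. The closest known reaction type is the anodic side-chain methoxylation of para-cresols and 4-methoxytoluenes to benzaldehyde dimethyl acetals. No ring is closed and no stereocentre is created; the geometry of 8 is lost on addition. The step needs attack at C7 in preference to ipso-methoxylation at C1, ring substitution and oxidative phenol coupling: the C4 oxygen is para to C7 so that the quinone methide is the conjugated outlet, both positions ortho to the phenol (C3–Br and C5–OMe) are occupied, and methoxide favours benzylic deprotonation. It must also stop at the acetal and spare the C–Br bonds: the acetal phenoxide is harder to oxidise than the cresolate and the charge is limited, and a Pt cathode of low hydrogen overpotential should discharge methanol before the aryl bromides.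

Step 3
Reactants: 9 2,3-dibromo-4-(dimethoxymethyl)-6-methoxyphenol; 10 water
Product: 11 2,3-dibromo-4-hydroxy-5-methoxybenzaldehyde
Conditions: 1 M aq. HCl, THF, rt
Reagents that add atoms: water, O
Why: Acid-catalysed acetal hydrolysis, made fast by the para hydroxyl that stabilises the oxocarbenium ion, in which the carbonyl oxygen comes from water (so step 2 fixes the C7 oxidation level, not the oxygen atom itself) and the aryl methyl ether and the bromides are inert to dilute acid at room temperature.

Step 4
Reactants: 11 2,3-dibromo-4-hydroxy-5-methoxybenzaldehyde
Product: 12 2,3-dibromo-4,5-dihydroxybenzaldehyde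
Conditions: AlCl3 (1.2 equiv), pyridine (4.5 equiv), CH2Cl2, reflux; then 2 M aq. HCl
Reagents that add atoms: none
Why: Chelation-assisted O-demethylation of an ortho-hydroxyanisole with AlCl3 and pyridine, the standard ether cleavage for vanillin and its bromo derivatives, in which aluminium binds O4 and O5, pyridine removes the activated methyl group by SN2 attack, and the acid quench should free the catechol without touching the aldehyde or the bromides.

Step 5
Reactants: 12 2,3-dibromo-4,5-dihydroxybenzaldehyde; 13 sulfur trioxide–pyridine complex
Product: 14 2,3-dibromo-4-formyl-6-hydroxyphenyl hydrogen sulfate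
Conditions: NEt3 (1.0 equiv), SO3·pyridine (1.05 equiv), MeCN, −10 °C to rt; then aq. KHCO3, C18 chromatography
Reagents that add atoms: sulfur trioxide–pyridine complex, O=S(=O)([O-])[n+]1ccccc1
Why: Sulfation of a phenoxide with a sulfur trioxide–amine complex, in which one equivalent of NEt3 ionises only the C4 hydroxyl (para to the formyl group and ortho to bromine, hence by far the more acidic), so that the C4 phenoxide and not the neutral C5 hydroxyl should take up sulfur trioxide.

Step 6
Reactants: 14 2,3-dibromo-4-formyl-6-hydroxyphenyl hydrogen sulfate; 15 acetic anhydride
Product: 16 3,4-dibromo-5-formyl-2-(sulfooxy)phenyl acetate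
Conditions: Ac2O (1.5 equiv), pyridine, 0 °C to rt
Reagents that add atoms: acetic anhydride, CC(=O)OC(C)=O
Why: Pyridine-mediated acetylation of the one remaining phenol, which keeps O5 out of the second sulfation, under conditions to which the sulfate monoester anion and the aldehyde are inert.

Step 7
Reactants: 16 3,4-dibromo-5-formyl-2-(sulfooxy)phenyl acetate
Product: 17 3,4-dibromo-5-(hydroxymethyl)-2-(sulfooxy)phenyl acetate
Conditions: NaBH4 (0.6 equiv), THF–H2O, 0 °C, short contact; NaH2PO4 quench
Reagents that add atoms: none
Why: Borohydride reduction of an aromatic aldehyde, which at 0 °C is much faster than attack on an aryl acetate (as in the reduction of 4-acetoxybenzaldehyde) and leaves the sulfate and the bromides alone, with no stereocentre arising.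

Step 8
Reactants: 17 3,4-dibromo-5-(hydroxymethyl)-2-(sulfooxy)phenyl acetate; 13 sulfur trioxide–pyridine complex
Product: 19 2,3-dibromo-5-hydroxy-4-(sulfooxy)benzyl hydrogen sulfate, via acetate disulfate 18 (not isolated)
Conditions: SO3·pyridine (3 equiv), DMF, 0 °C to rt; then 0.5 M aq. K2CO3, rt; C18 chromatography
Reagents that add atoms: sulfur trioxide–pyridine complex, O=S(=O)([O-])[n+]1ccccc1
Why: O-Sulfation of a primary alcohol with SO3·pyridine followed by mild carbonate hydrolysis of the aryl acetate in the same flask, where sulfate monoester anions survive aqueous carbonate and, because O4 is already sulfated, the benzylic sulfate cannot be expelled through a para-quinone methide.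

**Compound list**

1 | 2-methoxy-4-methylphenol | Cc1ccc(O)c(OC)c1 | starting material
2 | bromine | BrBr | starting material
3 | 2-bromo-6-methoxy-4-methylphenol | Cc1cc(OC)c(O)c(Br)c1 | intermediate
4 | 2,3-dibromo-6-methoxy-4-methylphenol | Cc1cc(OC)c(O)c(Br)c1Br | intermediate
5 | methanol | CO | starting material
6 | 2,3-dibromo-6-methoxy-4-methylidenecyclohexa-2,5-dien-1-one | C=C1C=C(OC)C(=O)C(Br)=C1Br | intermediate
7 | 2,3-dibromo-6-methoxy-4-(methoxymethyl)phenol | COCc1cc(OC)c(O)c(Br)c1Br | intermediate
8 | (4E)-2,3-dibromo-6-methoxy-4-(methoxymethylidene)cyclohexa-2,5-dien-1-one (geometry immaterial, drawn E) | CO/C=C1\C=C(OC)C(=O)C(Br)=C1Br | intermediate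
9 | 2,3-dibromo-4-(dimethoxymethyl)-6-methoxyphenol | COC(OC)c1cc(OC)c(O)c(Br)c1Br | intermediate
10 | water | O | starting material
11 | 2,3-dibromo-4-hydroxy-5-methoxybenzaldehyde | COc1cc(C=O)c(Br)c(Br)c1O | intermediate
12 | 2,3-dibromo-4,5-dihydroxybenzaldehyde | O=Cc1cc(O)c(O)c(Br)c1Br | intermediate
13 | sulfur trioxide–pyridine complex | O=S(=O)([O-])[n+]1ccccc1 | starting material
14 | 2,3-dibromo-4-formyl-6-hydroxyphenyl hydrogen sulfate | O=Cc1cc(O)c(OS(=O)(=O)O)c(Br)c1Br | intermediate
15 | acetic anhydride | CC(=O)OC(C)=O | starting material
16 | 3,4-dibromo-5-formyl-2-(sulfooxy)phenyl acetate | CC(=O)Oc1cc(C=O)c(Br)c(Br)c1OS(=O)(=O)O | intermediate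
17 | 3,4-dibromo-5-(hydroxymethyl)-2-(sulfooxy)phenyl acetate | CC(=O)Oc1cc(CO)c(Br)c(Br)c1OS(=O)(=O)O | intermediate
18 | 3,4-dibromo-2-(sulfooxy)-5-[(sulfooxy)methyl]phenyl acetate | CC(=O)Oc1cc(COS(=O)(=O)O)c(Br)c(Br)c1OS(=O)(=O)O | intermediate
19 | 2,3-dibromo-5-hydroxy-4-(sulfooxy)benzyl hydrogen sulfate | O=S(=O)(O)OCc1cc(O)c(OS(=O)(=O)O)c(Br)c1Br | target

**Step count**

Total steps: 8. Longest linear sequence: 8 (the route is fully linear).

**Steps most likely to fail**

Step 2. The oxidised phenol may be intercepted by methoxide at ring carbon C1 (ipso to the methyl group) or at C3 with loss of bromide. The oxidation may also run past the acetal, or the aryl bromides may be reduced at the cathode. The fallback sets out from 4 and returns at 11 without electrochemistry. Acetylation of 4 (Ac2O, pyridine) should give 2,3-dibromo-6-methoxy-4-methylphenyl acetate F1. Wohl–Ziegler bromination (N-bromosuccinimide 2.3 equiv, AIBN, PhCF3, reflux) should then give 2,3-dibromo-4-(dibromomethyl)-6-methoxyphenyl acetate F2. Aqueous NaOH in THF at rt would cleave the acetate, and the freed phenoxide would expel bromide and hydrolyse the dibromomethyl group to the aldehyde 11.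

Step 5. Sulfur trioxide may be taken up at the less hindered O5 or at both oxygens, giving isomeric salts that are hard to separate. The fallback sets out from 12 and returns at 16, replacing the direct selection by an acyl differentiation. Peracetylation (Ac2O, pyridine) should give 3,4-dibromo-5-formyl-1,2-phenylene diacetate F3. Selective methanolysis of the more electrophilic C4 acetate, which is para to the formyl group (KHCO3, MeOH, 0 °C), should give 3,4-dibromo-5-formyl-2-hydroxyphenyl acetate F4. Any acyl migration favours this isomer, because the more acidic oxygen stays free. Sulfation of the only free hydroxyl of F4 (SO3·pyridine, pyridine, rt) would give 16.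

Step 7. The aryl acetate may be cleaved by borohydride or alkoxide during the reduction, which would expose O5 to the following sulfation. The fallback sets out from 14 and returns at 19 without the acyl group. NaBH4 reduction of 14 (THF–H2O, 0 °C) should give 2,3-dibromo-6-hydroxy-4-(hydroxymethyl)phenyl hydrogen sulfate F5. Its primary alcohol would then be sulfated chemoselectively with SO3·pyridine (1.1 equiv) in DMF at 0 °C without added base, conditions under which a neutral, hindered phenol reacts much more slowly than an aliphatic hydroxyl. This gives 19 directly.

**Further compounds**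

F1 | step 2 | 2,3-dibromo-6-methoxy-4-methylphenyl acetate | CC(=O)Oc1c(OC)cc(C)c(Br)c1Br
F2 | step 2 | 2,3-dibromo-4-(dibromomethyl)-6-methoxyphenyl acetate | CC(=O)Oc1c(OC)cc(C(Br)Br)c(Br)c1Br
F3 | step 5 | 3,4-dibromo-5-formyl-1,2-phenylene diacetate | CC(=O)Oc1cc(C=O)c(Br)c(Br)c1OC(C)=O
F4 | step 5 | 3,4-dibromo-5-formyl-2-hydroxyphenyl acetate | CC(=O)Oc1cc(C=O)c(Br)c(Br)c1O
F5 | step 7 | 2,3-dibromo-6-hydroxy-4-(hydroxymethyl)phenyl hydrogen sulfate | OCc1cc(O)c(OS(=O)(=O)O)c(Br)c1Br
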